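**Plan**

1. Locants (lignan style): ring A = O–C7'H(aryl)–C8'H–C8(OAc)–C9H2; ring B = O–C7H(aryl)–C8–C8'H–C9'H2. Retrosynthesis: remove the acetate and phenol protecting groups; cut C7–C8 (ring B) back to a ring A ketone whose C9' oxygen carries the second aryl unit as a benzyl ether; cut that ether; last, cut C7'–C8' of ring A.
2. Enabling feature: in ring A the benzylic carbon C7' lies between the ring oxygen and C8', which bears the oxygenated one-carbon branch C9'. O–C7'(aryl)–C8'–C9'=O is an aldol retron whose aldol oxygen is the ring oxygen, so ring A is O-3, C-2, C-6, C-5 and C-4 of a 2-aryl-4,5-dihydro-1,3-dioxepine (a seven-membered cyclic vinyl acetal). A Lewis acid contracts that ring to ring A and pushes C-7 and O-1 out as the C9' formyl group.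
3. Forward: silylated vanillin + (Z)-but-2-ene-1,4-diol → 4,7-dihydro-1,3-dioxepine → meso epoxide → enantioselective isomerisation to the 5-silyloxy vinyl acetal → ring contraction (ring A) → benzyl ether and ketone → photocyclisation (ring B and the tertiary carbinol together) → acetate → free phenols.
4. Stereochemistry: the C8 carbinol centre comes from a chiral lithium amide desymmetrisation. In the contraction it sets C8' (allylic strain) and C7' (all-trans, thermodynamic). It is then erased by oxidation and made again in the photocyclisation, where the tether from C8' forces the cis ring fusion (C8) and the aryl group closes exo (C7).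

Key step: step 5

Assumption: the sense of the lithium amide desymmetrisation is assigned by analogy with cyclohexene oxide, so the (R)-diamine is specified for the (5S)-alcohol; if the sense is found reversed, the (S)-diamine is used and nothing else changes.

Abbreviations: Ar = 3-methoxy-4-[(triisopropylsilyl)oxy]phenyl. Dioxepine locants are written with a hyphen (O-1, C-2, O-3, C-4 to C-7), lignan locants without (C7, C8, C9, C7', C8', C9'). Mapping: C-2 = C7', O-3 = ring A oxygen, C-4 = C9, C-5 = C8, C-6 = C8', C-7 = C9', O-1 = the later ring B oxygen.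

**Route**

Step 1
Reactants: 1 vanillin (4-hydroxy-3-methoxybenzaldehyde)
Product: 2 3-methoxy-4-[(triisopropylsilyl)oxy]benzaldehyde (ArCHO)
Conditions: i-Pr3SiCl, imidazole, DMF, rt
Reagents that add atoms: chlorotriisopropylsilane, CC(C)[Si](Cl)(C(C)C)C(C)C
Why: Imidazole-promoted O-silylation of the phenol; the aryl triisopropylsilyl ether should withstand the amide base, the Lewis acid, mild acid and light used later, and buffered fluoride removes it at the end without touching the acetate or the benzylic ether bonds.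

Step 2
Reactants: 2 ArCHO; 3 (Z)-but-2-ene-1,4-diol
Product: 4 2-Ar-4,7-dihydro-1,3-dioxepine
Conditions: pyridinium p-toluenesulfonate (cat.), benzene, reflux, Dean–Stark trap
Reagents that add atoms: none
Why: Acid-catalysed acetalisation driven by azeotropic removal of water; the cis diol can close only to the seven-membered ring, which already holds the ring A oxygen, C7', C9, C8, C8' and C9' in one ring.

Step 3
Reactants: 4 2-Ar-4,7-dihydro-1,3-dioxepine
Product: 5 4-Ar-3,5,8-trioxabicyclo[5.1.0]octane (cis-fused epoxide, (1R,7S), meso; both orientations of Ar at the acetal carbon)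
Conditions: 3-chloroperoxybenzoic acid, NaHCO3, CH2Cl2, 0 °C to rt
Reagents that add atoms: 3-chloroperoxybenzoic acid, OOC(=O)c1cccc(Cl)c1
Why: Prilezhaev epoxidation of the ring cis-alkene, buffered to protect the acetal; the epoxide is meso for either orientation of the aryl group, so its two enantiotopic termini are ready for desymmetrisation.

Step 4
Reactants: 5 4-Ar-3,5,8-trioxabicyclo[5.1.0]octane
Product: 7 (5S)-2-Ar-5-[(triethylsilyl)oxy]-4,5-dihydro-1,3-dioxepine (both epimers at C-2), via lithium dioxepin-5-olate 6 (not isolated)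
Conditions: (R)-2-(pyrrolidin-1-ylmethyl)pyrrolidine (1.5 equiv), n-BuLi, THF, 0 °C to rt; then Et3SiCl, 0 °C
Reagents that add atoms: chlorotriethylsilane, CC[Si](Cl)(CC)CC
Why: Enantioselective rearrangement of a meso epoxide to an allylic alcohol by a chiral lithium amide: syn β-elimination removes one of the two enantiotopic O–CH2 protons, which opens the epoxide, fixes the C-5 carbinol centre (the future C8) as S under reagent control and leaves the double bond in the enol-ether position O-1–C-7=C-6 that the contraction needs; the alkoxide is trapped in the flask as the triethylsilyl ether, a poor leaving group.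

Step 5
Reactants: 7 (5S)-2-Ar-5-[(triethylsilyl)oxy]-4,5-dihydro-1,3-dioxepine
Product: 9 [(2S,3R,4S)-2-Ar-4-[(triethylsilyl)oxy]tetrahydrofuran-3-yl]methanol, via tetrahydrofuran-3-carbaldehyde 8 (not isolated)
Conditions: Me3SiOSO2CF3 (10 mol %), CH2Cl2, −78 to −20 °C; then Et3N, NaBH4, MeOH, −20 to 0 °C
Reagents that add atoms: none
Why: Me3SiOSO2CF3 silylates the enol-ether oxygen O-1 of the seven-membered vinyl acetal and breaks the O-1–C-2 bond, giving an aryl-stabilised oxocarbenium ion (C-2=O-3+) tethered through C-4–C-5 to a (Z)-silyl enol ether; its carbon C-6 then attacks C-2 (intramolecular Mukaiyama aldol addition to an oxocarbenium ion), so that O-3, C-2, C-6, C-5 and C-4 become ring A while C-7 and O-1 leave the ring as the formyl group and the silyl triflate is released again. The closest known reaction type is the Lewis-acid rearrangement of 2-substituted 4,5-dihydro-1,3-dioxepines to 2,3-disubstituted tetrahydrofuran-3-carbaldehydes (a Petasis–Ferrier-type 1,3-shift from oxygen to carbon), applied here to a 5-silyloxy member of that class. Ring A closes in the 5-(enolexo)-endo-trig mode, workable because the nucleophilic double bond lies outside the forming ring. C8' is controlled by the C8 silyloxy centre: allylic 1,3-strain in the (Z)-enol ether turns H-5 into the plane of the double bond, so the tethered cation reaches C-6 from the face that puts the formyl group trans to the silyloxy group; C7' is controlled thermodynamically, since reversible ionisation of the benzylic C–O bond under the Lewis acid on warming should lead to the all-trans (2S,3R,4S) isomer. The step needs acetal ionisation to win over loss of the allylic C-5 oxygen (secured by the silyl ether as a poor leaving group and by the aryl-stabilised cation) and needs the β-silyloxy aldehyde to survive, which is why it is reduced in the same flask.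

Step 6
Reactants: 2 ArCHO
Product: 10 ArCH2OH, {3-methoxy-4-[(triisopropylsilyl)oxy]phenyl}methanol
Conditions: NaBH4, MeOH, 0 °C
Reagents that add atoms: none
Why: Borohydride reduction of the aryl aldehyde to the benzylic alcohol; no stereocentre is involved.

Step 7
Reactants: 10 ArCH2OH
Product: 11 ArCH2 2,2,2-trichloroacetimidate
Conditions: Cl3CCN, 1,8-diazabicyclo[5.4.0]undec-7-ene (cat.), CH2Cl2, 0 °C
Reagents that add atoms: trichloroacetonitrile, N#CC(Cl)(Cl)Cl
Why: Base-catalysed addition of the alcohol to trichloroacetonitrile gives the imidate, an acid-activated benzyl donor of the 4-methoxybenzyl type.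

Step 8
Reactants: 9 [(2S,3R,4S)-2-Ar-4-[(triethylsilyl)oxy]tetrahydrofuran-3-yl]methanol; 11 ArCH2 2,2,2-trichloroacetimidate
Product: 13 (3S,4S,5S)-5-Ar-4-[(ArCH2O)methyl]tetrahydrofuran-3-ol, via triethylsilyl ether 12 (not isolated)
Conditions: pyridinium p-toluenesulfonate (cat.), CH2Cl2, 0 °C to rt; then MeOH, rt
Reagents that add atoms: none
Why: Acid-catalysed O-benzylation with a trichloroacetimidate (SN1 through the oxygen-stabilised benzylic cation) etherifies the primary alcohol without forming an alkoxide, so the neighbouring silyl group cannot migrate; the same mild acid then removes the secondary triethylsilyl ether by methanolysis, while the aryl silyl ethers, the benzylic ethers and the three stereocentres should stay untouched.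

Step 9
Reactants: 13 (3S,4S,5S)-5-Ar-4-[(ArCH2O)methyl]tetrahydrofuran-3-ol
Product: 14 (4R,5S)-5-Ar-4-[(ArCH2O)methyl]dihydrofuran-3(2H)-one
Conditions: Dess–Martin periodinane, pyridine, CH2Cl2, 0 °C to rt
Reagents that add atoms: none
Why: Dess–Martin oxidation under buffered, non-basic conditions should give the β,β'-dialkoxy ketone without β-elimination or epimerisation at C8' (trans to the aryl group, the stable arrangement); the C8 carbinol centre, having relayed its configuration to C7' and C8', is erased here on purpose.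

Step 10
Reactants: 14 (4R,5S)-5-Ar-4-[(ArCH2O)methyl]dihydrofuran-3(2H)-one
Product: 15 (1S,2R,5R,6S)-2,6-bis(Ar)-3,7-dioxabicyclo[3.3.0]octan-1-ol
Conditions: hν (medium-pressure mercury lamp, Pyrex filter), degassed benzene, rt
Reagents that add atoms: none
Why: Norrish–Yang photocyclisation: the n,π* excited ketone abstracts a benzylic hydrogen of the C9'–O–CH2Ar ether (1,6-hydrogen transfer, no γ-hydrogen being available) and the 1,5-biradical closes the C7–C8 bond to ring B and the tertiary carbinol; the short tether from C8' allows only the cis ring fusion (OH on C8 cis to H-8', hence 8S) and the aryl group on C7 should take the exo position on the convex face (7R), any 7-epimer being removed by chromatography.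

Step 11
Reactants: 15 (1S,2R,5R,6S)-2,6-bis(Ar)-3,7-dioxabicyclo[3.3.0]octan-1-ol
Product: 16 (1S,2R,5R,6S)-2,6-bis(Ar)-3,7-dioxabicyclo[3.3.0]oct-1-yl acetate
Conditions: Ac2O, Et3N, 4-(dimethylamino)pyridine, CH2Cl2, rt to 40 °C
Reagents that add atoms: acetic anhydride, CC(=O)OC(C)=O
Why: Nucleophile-catalysed acylation of the hindered tertiary bridgehead alcohol, the only free hydroxyl group left; the C–O bond is not touched, so the configuration is retained.

Step 12
Reactants: 16 (1S,2R,5R,6S)-2,6-bis(Ar)-3,7-dioxabicyclo[3.3.0]oct-1-yl acetate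
Product: 17 1-acetoxypinoresinol, (1S,2R,5R,6S)-2,6-bis(4-hydroxy-3-methoxyphenyl)-3,7-dioxabicyclo[3.3.0]oct-1-yl acetate
Conditions: Bu4NF, AcOH (1:1), THF, 0 °C
Reagents that add atoms: none
Why: Fluoride cleavage of the two aryl silyl ethers, buffered with acetic acid so that the phenoxides cannot attack the tertiary acetate or open the benzylic ether rings through quinone methides, should release the target.

**Compound list**

1 | vanillin | COc1cc(C=O)ccc1O | starting material
2 | 3-methoxy-4-[(triisopropylsilyl)oxy]benzaldehyde | COc1cc(C=O)ccc1O[Si](C(C)C)(C(C)C)C(C)C | intermediate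
3 | (Z)-but-2-ene-1,4-diol | OC/C=C\CO | starting material
4 | 2-Ar-4,7-dihydro-1,3-dioxepine | COc1cc(C2OC/C=C\CO2)ccc1O[Si](C(C)C)(C(C)C)C(C)C | intermediate
5 | 4-Ar-3,5,8-trioxabicyclo[5.1.0]octane (meso epoxide) | COc1cc(C2OC[C@H]3O[C@H]3CO2)ccc1O[Si](C(C)C)(C(C)C)C(C)C | intermediate
6 | lithium (5S)-2-Ar-4,5-dihydro-1,3-dioxepin-5-olate (not isolated) | [Li+].COc1cc(C2OC[C@@H]([O-])/C=C\O2)ccc1O[Si](C(C)C)(C(C)C)C(C)C | intermediate
7 | (5S)-2-Ar-5-[(triethylsilyl)oxy]-4,5-dihydro-1,3-dioxepine | COc1cc(C2OC[C@@H](O[Si](CC)(CC)CC)/C=C\O2)ccc1O[Si](C(C)C)(C(C)C)C(C)C | intermediate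
8 | (2S,3R,4S)-2-Ar-4-[(triethylsilyl)oxy]tetrahydrofuran-3-carbaldehyde (not isolated) | COc1cc([C@H]2OC[C@@H](O[Si](CC)(CC)CC)[C@@H]2C=O)ccc1O[Si](C(C)C)(C(C)C)C(C)C | intermediate
9 | [(2S,3R,4S)-2-Ar-4-[(triethylsilyl)oxy]tetrahydrofuran-3-yl]methanol | COc1cc([C@H]2OC[C@@H](O[Si](CC)(CC)CC)[C@@H]2CO)ccc1O[Si](C(C)C)(C(C)C)C(C)C | intermediate
10 | {3-methoxy-4-[(triisopropylsilyl)oxy]phenyl}methanol | COc1cc(CO)ccc1O[Si](C(C)C)(C(C)C)C(C)C | intermediate
11 | 3-methoxy-4-[(triisopropylsilyl)oxy]benzyl 2,2,2-trichloroacetimidate | COc1cc(COC(=N)C(Cl)(Cl)Cl)ccc1O[Si](C(C)C)(C(C)C)C(C)C | intermediate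
12 | (2S,3R,4S)-2-Ar-3-[(ArCH2O)methyl]-4-[(triethylsilyl)oxy]tetrahydrofuran (not isolated) | COc1cc([C@H]2OC[C@@H](O[Si](CC)(CC)CC)[C@@H]2COCc3ccc(O[Si](C(C)C)(C(C)C)C(C)C)c(OC)c3)ccc1O[Si](C(C)C)(C(C)C)C(C)C | intermediate
13 | (3S,4S,5S)-5-Ar-4-[(ArCH2O)methyl]tetrahydrofuran-3-ol | COc1cc([C@H]2OC[C@@H](O)[C@@H]2COCc3ccc(O[Si](C(C)C)(C(C)C)C(C)C)c(OC)c3)ccc1O[Si](C(C)C)(C(C)C)C(C)C | intermediate
14 | (4R,5S)-5-Ar-4-[(ArCH2O)methyl]dihydrofuran-3(2H)-one | COc1cc([C@H]2OCC(=O)[C@@H]2COCc3ccc(O[Si](C(C)C)(C(C)C)C(C)C)c(OC)c3)ccc1O[Si](C(C)C)(C(C)C)C(C)C | intermediate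
15 | (1S,2R,5R,6S)-2,6-bis(Ar)-3,7-dioxabicyclo[3.3.0]octan-1-ol | COc1cc([C@H]2OC[C@]3(O)[C@@H](c4ccc(O[Si](C(C)C)(C(C)C)C(C)C)c(OC)c4)OC[C@H]23)ccc1O[Si](C(C)C)(C(C)C)C(C)C | intermediate
16 | (1S,2R,5R,6S)-2,6-bis(Ar)-3,7-dioxabicyclo[3.3.0]oct-1-yl acetate | COc1cc([C@H]2OC[C@]3(OC(C)=O)[C@@H](c4ccc(O[Si](C(C)C)(C(C)C)C(C)C)c(OC)c4)OC[C@H]23)ccc1O[Si](C(C)C)(C(C)C)C(C)C | intermediate
17 | 1-acetoxypinoresinol | COc1cc([C@H]2OC[C@]3(OC(C)=O)[C@@H](c4ccc(O)c(OC)c4)OC[C@H]23)ccc1O | target

**Count and risks**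

Total steps: 12. Longest linear sequence: 10 (steps 1 to 5 and 8 to 12).

Most likely to fail:

1. Step 5 (ring contraction). What may go wrong: ionisation at the allylic C-5–O bond, or capture of the oxocarbenium ion by the silyloxy oxygen (acetal transposition to a dioxolane), in place of C–C bond formation; β-elimination of silanol from the aldehyde; incomplete equilibration at C7'. Fallback, from aldehyde 2 to ketone 14: the C7'–C8' bond is made by an aldol reaction and ring A is closed at the benzylic carbon instead.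
   - The dianion of commercial (R)-4-hydroxydihydrofuran-2(3H)-one (2 equiv LiN(i-Pr)2, THF, −78 °C) should add to 2 anti to the alkoxide and give the aldol lactone (3R,4R)-4-hydroxy-3-[hydroxy(Ar)methyl]dihydrofuran-2(3H)-one F1.
   - LiBH4 reduces it to (2R,3R)-3-[hydroxy(Ar)methyl]butane-1,2,4-triol F2.
   - Catalytic camphorsulfonic acid in CH2Cl2 ionises the benzylic carbinol and the C9 hydroxyl closes the 2,3-trans tetrahydrofuran (3R,4S,5S)-5-Ar-4-(hydroxymethyl)tetrahydrofuran-3-ol F3. This is the C8 epimer of desilylated 9; the (R)-lactone is chosen because it gives the correct C7'/C8' pair and C8 is oxidised anyway.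
   - Primary-selective benzylation with 1 equiv of imidate 11 (cat. pyridinium p-toluenesulfonate) gives (3R,4S,5S)-5-Ar-4-[(ArCH2O)methyl]tetrahydrofuran-3-ol F4, and Dess–Martin oxidation gives 14.

2. Step 4 (desymmetrisation). What may go wrong: weak discrimination between the two enantiotopic O–CH2 protons, made worse by the presence of two acetal epimers. Fallback, from epoxide 5 to vinyl acetal 7: the asymmetric event is moved from the deprotonation to a ketone reduction.
   - Achiral LiN(i-Pr)2 isomerises 5 to racemic 2-Ar-4,5-dihydro-1,3-dioxepin-5-ol F5.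
   - MnO2 oxidises it to the vinylogous ester 2-Ar-1,3-dioxepin-5(4H)-one F6.
   - Corey–Bakshi–Shibata reduction ((S)-1-methyl-3,3-diphenyltetrahydro-1H,3H-pyrrolo[1,2-c][1,3,2]oxazaborole, catecholborane, toluene, −78 °C; the enol-ether double bond acts as the large group) should give (5S)-2-Ar-4,5-dihydro-1,3-dioxepin-5-ol F7.
   - Et3SiCl and imidazole give 7.

3. Step 10 (photocyclisation). What may go wrong: α-cleavage of the excited oxacyclopentanone outrunning hydrogen transfer, or unselective biradical closure at C7. Fallback, from ketone 14 to 15: the C8 oxygen is delivered to an alkene instead of the C7 carbon to a ketone.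
   - Alcohol 10 is converted with PBr3 into 4-(bromomethyl)-2-methoxy-1-[(triisopropylsilyl)oxy]benzene F8 and with PPh3 into (ArCH2)triphenylphosphonium bromide F9.
   - Its ylide (NaN(SiMe3)2, THF) olefinates 14 to the benzylidene compound (2S,3R)-2-Ar-4-(Ar-methylidene)-3-[(ArCH2O)methyl]tetrahydrofuran F10 (either alkene geometry).
   - Dihydroxylation (OsO4 cat., N-methylmorpholine N-oxide) anti to the C9' branch should give (3S,4R,5S)-5-Ar-3-[hydroxy(Ar)methyl]-4-[(ArCH2O)methyl]tetrahydrofuran-3-ol F11.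
   - BF3·OEt2 at low temperature ionises the benzylic C7 carbinol; the C9' ether oxygen closes ring B with the aryl group exo and sheds its electron-rich benzyl group, which gives 15.

Further compounds
F1 | step 5 | (3R,4R)-4-hydroxy-3-[hydroxy(Ar)methyl]dihydrofuran-2(3H)-one (carbinol epimers) | O=C1OC[C@H](O)[C@H]1C(O)c2ccc(O[Si](C(C)C)(C(C)C)C(C)C)c(OC)c2
F2 | step 5 | (2R,3R)-3-[hydroxy(Ar)methyl]butane-1,2,4-triol (carbinol epimers) | OC[C@H](O)[C@H](CO)C(O)c1ccc(O[Si](C(C)C)(C(C)C)C(C)C)c(OC)c1
F3 | step 5 | (3R,4S,5S)-5-Ar-4-(hydroxymethyl)tetrahydrofuran-3-ol | COc1cc([C@H]2OC[C@H](O)[C@@H]2CO)ccc1O[Si](C(C)C)(C(C)C)C(C)C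
F4 | step 5 | (3R,4S,5S)-5-Ar-4-[(ArCH2O)methyl]tetrahydrofuran-3-ol | COc1cc([C@H]2OC[C@H](O)[C@@H]2COCc3ccc(O[Si](C(C)C)(C(C)C)C(C)C)c(OC)c3)ccc1O[Si](C(C)C)(C(C)C)C(C)C
F5 | step 4 | racemic 2-Ar-4,5-dihydro-1,3-dioxepin-5-ol | COc1cc(C2OCC(O)/C=C\O2)ccc1O[Si](C(C)C)(C(C)C)C(C)C
F6 | step 4 | 2-Ar-1,3-dioxepin-5(4H)-one | COc1cc(C2OCC(=O)/C=C\O2)ccc1O[Si](C(C)C)(C(C)C)C(C)C
F7 | step 4 | (5S)-2-Ar-4,5-dihydro-1,3-dioxepin-5-ol | COc1cc(C2OC[C@@H](O)/C=C\O2)ccc1O[Si](C(C)C)(C(C)C)C(C)C
F8 | step 10 | 4-(bromomethyl)-2-methoxy-1-[(triisopropylsilyl)oxy]benzene | COc1cc(CBr)ccc1O[Si](C(C)C)(C(C)C)C(C)C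
F9 | step 10 | {3-methoxy-4-[(triisopropylsilyl)oxy]benzyl}triphenylphosphonium bromide | COc1cc(C[P+](c2ccccc2)(c2ccccc2)c2ccccc2)ccc1O[Si](C(C)C)(C(C)C)C(C)C.[Br-]
F10 | step 10 | (2S,3R)-2-Ar-4-(Ar-methylidene)-3-[(ArCH2O)methyl]tetrahydrofuran | COc1cc([C@H]2OCC(=Cc3ccc(O[Si](C(C)C)(C(C)C)C(C)C)c(OC)c3)[C@@H]2COCc4ccc(O[Si](C(C)C)(C(C)C)C(C)C)c(OC)c4)ccc1O[Si](C(C)C)(C(C)C)C(C)C
F11 | step 10 | (3S,4R,5S)-5-Ar-3-[hydroxy(Ar)methyl]-4-[(ArCH2O)methyl]tetrahydrofuran-3-ol | COc1cc([C@H]2OC[C@](O)(C(O)c3ccc(O[Si](C(C)C)(C(C)C)C(C)C)c(OC)c3)[C@@H]2COCc4ccc(O[Si](C(C)C)(C(C)C)C(C)C)c(OC)c4)ccc1O[Si](C(C)C)(C(C)C)C(C)C
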